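**Assumption:** 19 has no stereocentre, and its 19-membered ring is taken to be conformationally mobile, so no axial or planar chirality has to be controlled.

## The problem

Compound 19 is a macrocyclic bis(bibenzyl). Four benzene rings are tied into one 19-membered ring by two diaryl ether oxygens (ring A to ring B, ring C to ring D) and two CH2–CH2 bridges (ring B to ring C, ring D to ring A). Ring A is an anisole with the ether oxygen ortho and the bridge para to OMe; ring B is a para-phenylene; ring C is a phenol with the ether oxygen ortho and the bridge para to OH; ring D is a bare meta-phenylene. With no stereocentre, the tasks are the substitution pattern of the two 1,2,4-trisubstituted rings and closure of a large ring against oligomerization. The ring C hydroxyl must stay distinguishable from the ring A methyl ether to the end, so it needs a protecting group that leaves without harming OMe. The diaryl ethers are robust, but the handles for a late C–C coupling are not: an aryl iodide would not outlast a copper-mediated ether synthesis and an amine would compete in it, so the order of unveiling matters. The enabling feature is the bridge between the ring B carbon para to its ether oxygen and the ring C carbon para to the hydroxyl. It is two carbons between two aryl carbons, which a 1,2-dimetallated ethene can deliver to two aryl halides in one operation. The alkene so formed costs nothing, because the hydrogenation that saturates it also frees the phenol.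

## Retrosynthesis

**19 from 18.** No skeletal bond is cut. The B–C bridge is taken back to an E-alkene and the phenol to its benzyl ether, giving the macrocyclic stilbene 18. One hydrogenation over palladium on carbon should do both. Benzyl is preferred to a second methyl ether (which could not be told from the ring A methoxy group) and to a silyl ether (less sure to survive the base and heat of the ether syntheses).

**18 from 14 and 15.** Both aryl–vinyl bonds of the bridge are cut, leading to the open-chain diiodide 14 and commercial (E)-1,2-bis(tributylstannyl)ethene 15. A Wittig or McMurry closure at the same bridge would need two different one-carbon handles carried and differentiated through the synthesis. A macrocyclic Ullmann etherification would need high temperature and high dilution together. The two-carbon linchpin asks only for two identical C–I bonds on an otherwise inert tetra-aryl chain. The forward reaction is a double Stille coupling in which the second, ring-closing event is intramolecular.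

**14 from 12 and 11.** The C–I bonds are traced to C–N bonds: diiodide 14 from dianiline 12, and 12 from the dinitro compound 11. Iodine cannot be carried through the copper-mediated ether synthesis, and electrophilic iodination would not discriminate among four oxygenated rings. A nitro group fixes the position unambiguously, is inert to copper, and on ring B also activates the ring for the ether-forming substitution. The forward steps are a metal reduction that spares the benzyl ether and a twofold Sandmeyer-type iodination.

**11 from 8 and 10.** The bond from the ring D oxygen to ring C is cut, giving phenol 8 and 1-(benzyloxy)-2-bromo-4-nitrobenzene 10, the benzyl ether of commercial 2-bromo-4-nitrophenol 9. In 10 the bromide is meta to the nitro group, so SNAr is closed and an Ullmann coupling is required. In return, 9 supplies the whole 1,2,4-pattern of ring C in one purchased compound. Compound 8 is half the size of 11 and carries a single nucleophilic site.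

**8 from 7, and 7 from 5 and 2.** The D–A bridge is taken back to the alkene of stilbene 7, which is cut into aldehyde 5 and the phosphonium salt 2. Salt 2 is made in one step from 3-hydroxybenzyl alcohol 1. A Wittig reaction is the shortest union of a benzaldehyde and a benzyl unit. The alkene is saturated by diimide at once, because catalytic hydrogenation would also reduce the nitro group to an amine that competes in the Ullmann step. An alkene left in the chain could also enter Heck pathways during the key step.

**5 from 3 and 4.** The bond from the ring A oxygen to ring B is cut, giving isovanillin 3 and 1-fluoro-4-nitrobenzene 4. Isovanillin carries the whole pattern of ring A, and the para-nitro group makes the forward step a plain SNAr.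

## Roads not taken

**Alternative 1:** Here ring B is not bought but built. Two C–C bonds of the future ring B are cut, giving the open-chain precursor A2. A2 carries a 2-aryloxybuta-1,3-diene on the ring A oxygen and a terminal ynone tethered through ring C. Heating A2 at high dilution would form the six-membered carbocycle and the macrocycle in one Diels–Alder step, giving the cyclohexa-1,4-diene ketone A1.

- Merits: two C–C bonds and two rings form in a thermal step without tin or palladium. The oxygen on the diene and the carbonyl on the alkyne reinforce each other toward the para pattern that ring B needs.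
- Weak points: the 2-aryloxybutadiene is an acid-labile, polymerizable enol ether that is not trivial to install on a hindered guaiacol-type oxygen. The terminal ynone is a strong Michael acceptor that must survive assembly. The cycloaddition must close a large ring with no preorganization while intermolecular addition stays open. A1 still needs aromatization, removal of the bridge carbonyl and debenzylation to reach 19.
- Comparison: this road is better in avoiding stoichiometric organotin and diazonium chemistry. The chosen plan sets against that a precursor (14) made from four commercial arenes by routine reactions, all four rings present from the start, and one step after ring closure.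

**Alternative 2:** The bond from the ring D oxygen to the ring C carbon ortho to OH is cut, with ring C carried as a cyclohexanone. In the precursor A4 the ring D phenol faces a bromide alpha to the ketone. Cs2CO3 in DMF at high dilution would close the ring by SN2 etherification to the 2-aryloxycyclohexanone A3, which is then dehydrogenated to the phenol of 19.

- Merits: caesium phenoxide macro-etherification is among the most dependable macrocyclizations. The Ullmann coupling at a hindered bromide, the weakest ordinary step of the chosen route, disappears. Ring C needs no protecting group.
- Weak points: a secondary alpha-bromo ketone invites elimination to the enone and Favorskii-type rearrangement beside substitution. The bromide must be introduced while a free phenol and an anisole ring, both readily brominated, are present or about to be unveiled, so protection returns by another door. A3 is formed as a mixture of diastereomers. The closing dehydrogenation must remove four hydrogens from the carbocycle without touching two bibenzyl bridges or cleaving the alpha-aryloxy C–O bond. Building the saturated ring C surrogate with its two-carbon link to ring B costs more steps than buying 9.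
- Comparison: the ring closure itself is probably more reliable here than a double Stille coupling. The chosen plan answers with an endgame of one clean hydrogenation instead of a late oxidation on a complex macrocycle.

**Alternative 3:** The bond between ring A (the carbon para to OMe) and the adjacent bridge carbon is cut. The precursor A6 is an arylacetic acid on ring D with the ring C phenol masked as a mesylate. After activation with (COCl)2 and ionization with SnCl4 at high dilution, acylation of ring A para to OMe would give the macrocyclic ketone A5.

- Merits: no organometallic reagent is needed, and ring A needs no handle because the methoxy group directs the electrophile. The mesylate protects the phenol and also deactivates ring C toward acylation.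
- Weak points: site selectivity rests on electronics alone. The position para to the aryloxy oxygen of ring A and the positions ortho to oxygen on ring B are also activated and would give isomeric rings. Arylacetyl chlorides under Lewis acids can lose CO or form ketenes and oligomerize. SnCl4 binds the ether oxygens. A5 then needs deoxygenation of the bridge ketone and cleavage of the mesylate, two steps against one.
- Comparison: the precursor A6 is about as long to make as 14 and avoids tin and the Sandmeyer sequence, which counts in its favour. The chosen plan offers bond-forming sites fixed by two C–I bonds instead of by relative ring nucleophilicity.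

Key step: step 9

## Route

**Step 1**
Reactants: 1 3-hydroxybenzyl alcohol
Product: 2 (3-hydroxybenzyl)triphenylphosphonium bromide
Conditions: PPh3·HBr, MeCN, reflux
Reagents that add atoms: triphenylphosphine hydrobromide, Br.c1ccc(cc1)P(c1ccccc1)c1ccccc1
Why: One-pot phosphonium salt formation: the acid turns the benzylic hydroxyl into a leaving group, bromide and then PPh3 substitute at the benzylic carbon, and the phenol does not interfere.

**Step 2**
Reactants: 3 isovanillin (3-hydroxy-4-methoxybenzaldehyde); 4 1-fluoro-4-nitrobenzene
Product: 5 4-methoxy-3-(4-nitrophenoxy)benzaldehyde
Conditions: K2CO3, DMF, 90 °C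
Reagents that add atoms: none
Why: Nucleophilic aromatic substitution (SNAr): the phenoxide of 3 adds para to the nitro group of 4 and fluoride leaves from the Meisenheimer adduct; the aldehyde has no alpha hydrogen and is inert to carbonate.

**Step 3**
Reactants: 2 (3-hydroxybenzyl)triphenylphosphonium bromide; 5 4-methoxy-3-(4-nitrophenoxy)benzaldehyde
Product: 7 3-{2-[4-methoxy-3-(4-nitrophenoxy)phenyl]ethenyl}phenol (E/Z mixture), via phenoxide ylide 6 (not isolated)
Conditions: KOtBu (2.05 equiv), THF, 0 °C; then 5, 0 °C to rt; 1 M HCl quench
Reagents that add atoms: none
Why: Wittig olefination with a semi-stabilized benzylic ylide; the first equivalent of base only forms the phenoxide, which sits meta to the ylide carbon and so can neither expel PPh3 nor quench the ylide. The E/Z ratio is irrelevant because step 4 removes the double bond.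

**Step 4**
Reactants: 7 3-{2-[4-methoxy-3-(4-nitrophenoxy)phenyl]ethenyl}phenol (E/Z mixture)
Product: 8 3-{2-[4-methoxy-3-(4-nitrophenoxy)phenyl]ethyl}phenol
Conditions: TsNHNH2, NaOAc, THF/H2O, reflux
Reagents that add atoms: none
Why: Diimide reduction: HN=NH released from the sulfonyl hydrazide transfers two hydrogens concertedly to the nonpolar C=C bond of both isomers and leaves the nitro group untouched, which catalytic hydrogenation would not.

**Step 5**
Reactants: 9 2-bromo-4-nitrophenol
Product: 10 1-(benzyloxy)-2-bromo-4-nitrobenzene
Conditions: BnBr, K2CO3, DMF, 60 °C
Reagents that add atoms: benzyl bromide, BrCc1ccccc1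
Why: Williamson ether synthesis (SN2) of the acidic nitrophenol; benzyl is chosen because step 10 removes it under the conditions that saturate the stilbene.

**Step 6**
Reactants: 8 3-{2-[4-methoxy-3-(4-nitrophenoxy)phenyl]ethyl}phenol; 10 1-(benzyloxy)-2-bromo-4-nitrobenzene
Product: 11 1-(benzyloxy)-2-(3-{2-[4-methoxy-3-(4-nitrophenoxy)phenyl]ethyl}phenoxy)-4-nitrobenzene
Conditions: CuI (20 mol %), N,N-dimethylglycine hydrochloride, Cs2CO3, dioxane, 100 °C
Reagents that add atoms: none
Why: Ullmann diaryl ether synthesis with monovalent copper and an amino acid ligand; the bromide of 10 is meta to the nitro group and closed to SNAr, but the electron-poor ring should undergo oxidative addition readily, and 8 offers one phenol as the only nucleophile. Nitro groups and the benzyl ether are tolerated, and the weakly polar solvent disfavours uncatalysed ether exchange.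

**Step 7**
Reactants: 11 1-(benzyloxy)-2-(3-{2-[4-methoxy-3-(4-nitrophenoxy)phenyl]ethyl}phenoxy)-4-nitrobenzene
Product: 12 4-(benzyloxy)-3-(3-{2-[3-(4-aminophenoxy)-4-methoxyphenyl]ethyl}phenoxy)aniline
Conditions: Fe powder, NH4Cl, EtOH/THF/H2O, 75 °C
Reagents that add atoms: none
Why: Béchamp-type reduction of both nitro groups by iron metal in buffered aqueous alcohol; electron-transfer conditions leave the benzyl ether intact, which hydrogenation over palladium would not guarantee.

**Step 8**
Reactants: 12 4-(benzyloxy)-3-(3-{2-[3-(4-aminophenoxy)-4-methoxyphenyl]ethyl}phenoxy)aniline
Product: 14 1-(benzyloxy)-4-iodo-2-(3-{2-[3-(4-iodophenoxy)-4-methoxyphenyl]ethyl}phenoxy)benzene, via bis(diazonium) ditosylate 13 (not isolated)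
Conditions: p-TsOH·H2O, NaNO2, KI, MeCN/H2O, 10 °C to rt
Reagents that add atoms: potassium iodide, [K+].[I-]
Why: Sandmeyer-type iododediazoniation: both anilines are diazotized in acetonitrile, where the lipophilic substrate dissolves and arenediazonium tosylates are stable, and iodide reduces each diazonium ion to an aryl radical that is trapped as the aryl iodide without copper. The iodine atoms take the positions of the former nitro groups, para to the ring B ether oxygen and para to the ring C benzyloxy group.

**Step 9**
Reactants: 14 1-(benzyloxy)-4-iodo-2-(3-{2-[3-(4-iodophenoxy)-4-methoxyphenyl]ethyl}phenoxy)benzene; 15 (E)-1,2-bis(tributylstannyl)ethene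
Product: 18 macrocyclic E-stilbene benzyl ether (the 19-membered ring of 19 with an E double bond in place of the CH2–CH2 bridge between rings B and C and a benzyl ether on the ring C oxygen), via ring B styrylstannane 16 (not isolated), via ring C styrylstannane 17 (not isolated)
Conditions: Pd(PPh3)4 (20 mol %), PhMe, 100 °C; 14 and 15 (1.05 equiv) added together by syringe pump over 12 h, final concentration 1 mM; aq. KF work-up
Reagents that add atoms: none
Why: Two Stille cross-couplings run in one flask: zerovalent palladium inserts into one C–I bond of 14, the arylpalladium iodide transmetalates with one tin terminus of 15, and reductive elimination gives a tethered styrylstannane (16 or 17, depending on which iodide reacts first; both converge). A second oxidative addition at the remaining iodide, intramolecular transmetalation and reductive elimination form the second aryl–vinyl bond. The closest known reaction type is the stitching macrocyclization of a dihalide with a 1,2-distannylethene used to close macrocyclic polyenes. The 19-membered ring closes by C(sp2)–C(sp2) reductive elimination from a macrocyclic aryl(vinyl)palladium intermediate. No stereocentre is formed, and the E geometry is carried over from 15 because transmetalation at vinyl carbon proceeds with retention. The step needs cyclization to outrun oligomerization and the capping of both iodides by two molecules of 15; slow joint addition of near-equimolar 14 and 15 keeps both dilute, and the second coupling is intramolecular. Site selectivity is fixed by the two C–I bonds, and the benzyl, methyl and diaryl ethers are inert to the catalyst.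

**Step 10**
Reactants: 18 macrocyclic E-stilbene benzyl ether
Product: 19 target macrocycle (CNP0132125.0)
Conditions: H2 (1 atm), 10% Pd/C, EtOAc/MeOH, rt
Reagents that add atoms: none
Why: Heterogeneous catalytic hydrogenation: addition of H2 to the stilbene and hydrogenolysis of the benzylic C–O bond occur on the same catalyst, while the methyl ether, diaryl ethers and arene rings are inert at 1 atm and room temperature. Tin residues are removed with fluoride in step 9 so that the catalyst is not poisoned.

## Compound list

1 | 3-hydroxybenzyl alcohol | OCc1cccc(O)c1 | starting material
2 | (3-hydroxybenzyl)triphenylphosphonium bromide | [Br-].Oc1cccc(C[P+](c2ccccc2)(c2ccccc2)c2ccccc2)c1 | intermediate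
3 | isovanillin | COc1ccc(C=O)cc1O | starting material
4 | 1-fluoro-4-nitrobenzene | O=[N+]([O-])c1ccc(F)cc1 | starting material
5 | 4-methoxy-3-(4-nitrophenoxy)benzaldehyde | COc1ccc(C=O)cc1Oc1ccc(cc1)[N+](=O)[O-] | intermediate
6 | potassium 3-[(triphenylphosphoranylidene)methyl]phenolate (phenoxide ylide, not isolated) | [K+].[O-]c1cccc(C=P(c2ccccc2)(c2ccccc2)c2ccccc2)c1 | intermediate
7 | 3-{2-[4-methoxy-3-(4-nitrophenoxy)phenyl]ethenyl}phenol (E/Z mixture, geometry not defined) | COc1ccc(C=Cc2cccc(O)c2)cc1Oc1ccc(cc1)[N+](=O)[O-] | intermediate
8 | 3-{2-[4-methoxy-3-(4-nitrophenoxy)phenyl]ethyl}phenol | COc1ccc(CCc2cccc(O)c2)cc1Oc1ccc(cc1)[N+](=O)[O-] | intermediate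
9 | 2-bromo-4-nitrophenol | Oc1ccc(cc1Br)[N+](=O)[O-] | starting material
10 | 1-(benzyloxy)-2-bromo-4-nitrobenzene | O=[N+]([O-])c1ccc(OCc2ccccc2)c(Br)c1 | intermediate
11 | 1-(benzyloxy)-2-(3-{2-[4-methoxy-3-(4-nitrophenoxy)phenyl]ethyl}phenoxy)-4-nitrobenzene | COc1ccc(CCc2cccc(Oc3cc(ccc3OCc3ccccc3)[N+](=O)[O-])c2)cc1Oc1ccc(cc1)[N+](=O)[O-] | intermediate
12 | 4-(benzyloxy)-3-(3-{2-[3-(4-aminophenoxy)-4-methoxyphenyl]ethyl}phenoxy)aniline | COc1ccc(CCc2cccc(Oc3cc(N)ccc3OCc3ccccc3)c2)cc1Oc1ccc(N)cc1 | intermediate
13 | bis(diazonium) ditosylate of 12 (not isolated) | COc1ccc(CCc2cccc(Oc3cc([N+]#N)ccc3OCc3ccccc3)c2)cc1Oc1ccc([N+]#N)cc1.Cc1ccc(cc1)S(=O)(=O)[O-].Cc1ccc(cc1)S(=O)(=O)[O-] | intermediate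
14 | open-chain diiodide, 1-(benzyloxy)-4-iodo-2-(3-{2-[3-(4-iodophenoxy)-4-methoxyphenyl]ethyl}phenoxy)benzene | COc1ccc(CCc2cccc(Oc3cc(I)ccc3OCc3ccccc3)c2)cc1Oc1ccc(I)cc1 | intermediate
15 | (E)-1,2-bis(tributylstannyl)ethene | CCCC[Sn](CCCC)(CCCC)/C=C/[Sn](CCCC)(CCCC)CCCC | starting material
16 | ring B (E)-styrylstannane with the ring C iodide intact (not isolated) | COc1ccc(CCc2cccc(Oc3cc(I)ccc3OCc3ccccc3)c2)cc1Oc1ccc(/C=C/[Sn](CCCC)(CCCC)CCCC)cc1 | intermediate
17 | ring C (E)-styrylstannane with the ring B iodide intact (not isolated) | COc1ccc(CCc2cccc(Oc3cc(/C=C/[Sn](CCCC)(CCCC)CCCC)ccc3OCc3ccccc3)c2)cc1Oc1ccc(I)cc1 | intermediate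
18 | macrocyclic E-stilbene benzyl ether | COc1ccc2cc1Oc1ccc(cc1)/C=C/c1ccc(OCc3ccccc3)c(c1)Oc1cccc(c1)CC2 | intermediate
19 | target macrocycle CNP0132125.0 (no stereocentre) | COc1ccc2cc1Oc1ccc(cc1)CCc1ccc(O)c(c1)Oc1cccc(c1)CC2 | target

## Step count and risks

Total step count: 10. Longest linear sequence: 8 steps (steps 2, 3, 4, 6, 7, 8, 9, 10 from isovanillin 3; equally steps 1, 3, 4, 6, 7, 8, 9, 10 from 1).

**Step 9 (key step).** The most likely failures are intermolecular coupling of the tethered stannane (oligomerization), capping of both iodides by two separate molecules of 15, and protodestannylation of the intermediate before the ring closes. Strain in placing an E-alkene in the ring would slow the second coupling and favour all three. The fallback sets out from 14. A twofold Stille coupling with tributyl(vinyl)stannane (Pd(PPh3)4, PhMe, 100 °C), which is intermolecular and needs no dilution, should give the bis-styrene F1. Ring-closing metathesis of F1 with the second-generation Grubbs catalyst in dilute toluene then forms the bridge C=C bond with loss of ethene, in place of the two aryl–vinyl bonds. This returns to the route at 18. Any Z isomer F2 formed beside it is carried into step 10 as well, since hydrogenation erases the geometry.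

**Step 6.** Oxidative addition and aryloxide transfer at a bromide flanked by the benzyloxy group may be slow. At 100 °C, reductive debromination and uncatalysed ether exchange could then take over, through phenoxide attack at a carbon para to a nitro group. The fallback sets out from 10. Miyaura borylation (B2pin2, Pd(dppf)Cl2, KOAc, dioxane, 80 °C) should give the pinacol boronate F3. Oxidative cleavage of the diol (NaIO4, NH4OAc, acetone/H2O) gives the boronic acid F4. A Chan–Lam coupling of F4 with phenol 8 (Cu(OAc)2, pyridine, 4 Å molecular sieves, CH2Cl2, air, rt) then forms the same C–O bond oxidatively at room temperature, without hot phenoxide, and returns to the route at 11.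

**Step 8.** Diazotization of one of the two amino groups may lag. A diazonium ion could then couple with a remaining amine or an electron-rich ring, and diazonium groups could be lost by reduction or hydrolysis in the aqueous iodide medium. The fallback sets out from 12 and separates diazotization from iodination. Diazotization at 0 °C (NaNO2, aq. HCl, MeCN) followed by a quench into Et2NH/K2CO3 should give the bis(diethyltriazene) F5, which can be purified. Heating F5 with MeI in a sealed tube at 120 °C releases the aryl iodides under anhydrous conditions and returns to the route at 14.

**Step 3.** The olefination may be sluggish because the ylide carries a phenoxide (low solubility, aggregation). The phenoxide or residual alkoxide could also attack the nitro-activated diaryl ether of 5. The fallback sets out from 5. Methylenation (Ph3PCH3Br, KOtBu, THF, 0 °C) should give the styrene F6. A Heck reaction of F6 with 3-iodophenol (Pd(OAc)2, P(o-tol)3, Et3N, MeCN, 80 °C) builds the same stilbene without a phenoxide ylide and returns to the route at 7 as its E isomer.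

## Further compounds

F1 | step 9 | 1-(benzyloxy)-4-ethenyl-2-(3-{2-[3-(4-ethenylphenoxy)-4-methoxyphenyl]ethyl}phenoxy)benzene (bis-styrene) | COc1ccc(CCc2cccc(Oc3cc(C=C)ccc3OCc3ccccc3)c2)cc1Oc1ccc(C=C)cc1
F2 | step 9 | Z isomer of macrocyclic stilbene benzyl ether 18 | COc1ccc2cc1Oc1ccc(cc1)/C=C\c1ccc(OCc3ccccc3)c(c1)Oc1cccc(c1)CC2
F3 | step 6 | 2-[2-(benzyloxy)-5-nitrophenyl]-4,4,5,5-tetramethyl-1,3,2-dioxaborolane | CC1(C)OB(OC1(C)C)c1cc(ccc1OCc1ccccc1)[N+](=O)[O-]
F4 | step 6 | [2-(benzyloxy)-5-nitrophenyl]boronic acid | OB(O)c1cc(ccc1OCc1ccccc1)[N+](=O)[O-]
F5 | step 8 | bis(3,3-diethyltriazene) of 12 (both N=N bonds E) | COc1ccc(CCc2cccc(Oc3cc(/N=N/N(CC)CC)ccc3OCc3ccccc3)c2)cc1Oc1ccc(/N=N/N(CC)CC)cc1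
F6 | step 3 | 4-ethenyl-1-methoxy-2-(4-nitrophenoxy)benzene | COc1ccc(C=C)cc1Oc1ccc(cc1)[N+](=O)[O-]
A1 | alternative 1 | macrocyclic cyclohexa-1,4-diene ketone | COc1ccc2cc1OC1=CCC(=CC1)C(=O)Cc1ccc(OCc3ccccc3)c(c1)Oc1cccc(c1)CC2
A2 | alternative 1 | open-chain 2-aryloxybuta-1,3-diene with tethered terminal ynone | C=CC(=C)Oc1cc(CCc2cccc(Oc3cc(CC(=O)C#C)ccc3OCc3ccccc3)c2)ccc1OC
A3 | alternative 2 | macrocyclic 2-aryloxycyclohexanone (mixture of diastereomers, configuration not defined) | COc1ccc2cc1Oc1ccc(cc1)CCC1CCC(=O)C(C1)Oc1cccc(c1)CC2
A4 | alternative 2 | open-chain 2-bromocyclohexanone with free ring D phenol (configuration not defined) | COc1ccc(CCc2cccc(O)c2)cc1Oc1ccc(CCC2CCC(=O)C(Br)C2)cc1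
A5 | alternative 3 | macrocyclic aryl ketone mesylate | COc1ccc2cc1Oc1ccc(cc1)CCc1ccc(OS(C)(=O)=O)c(c1)Oc1cccc(c1)CC2=O
A6 | alternative 3 | open-chain ring D arylacetic acid with ring C mesylate | COc1ccccc1Oc1ccc(CCc2ccc(OS(C)(=O)=O)c(Oc3cccc(CC(=O)O)c3)c2)cc1
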